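| flask | substrate | coupling partner | remark | time |
|---|---|---|---|---|
| Thursday's | 0.057 M (fed, over 20 min) | 0.057 M | run made earlier; the fed solution adds 0.50 times the starting volume |  |
| Friday's | 0.057 M (fed, over 20 min) | 0.086 M | run made earlier; the fed solution adds 0.50 times the starting volume |  |
| Wednesday's | 0.11 M (fed, over 20 min) | 0.114 M | run made earlier; the fed solution adds 0.50 times the starting volume |  |
| flask | 0.057 M (fed, over 20 min) | 0.114 M | the fed solution adds 0.50 times the starting volume | 40 h |

| Thursday's: time / h | Thursday's: single product / % | Friday's: time / h | Friday's: single product / % | Wednesday's: time / h | Wednesday's: single product / % |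
|---|---|---|---|---|---|
| 0.250 | 3.0 | 0.250 | 3.8 | 0.250 | 3.9 |
| 1.00 | 9.6 | 1.00 | 10.3 | 1.00 | 11.1 |
| 5.00 | 6.7 | 5.00 | 5.2 | 5.00 | 6.3 |
| 25.0 | 5.2 | 25.0 | 2.4 | 25.0 | 3.9 |

(standard deviation of a reading: 0.5 percentage points)

1. the best time, 40 h at the latest, for single product
2. the amount of single product, in percent of the substrate charged, at that time

- what is said of by-product includes crystals
- amounts are per litre of the starting volume; all of the dose is in the solution fed
- crystals is a solid; its amount is given per volume of the solution
- what was read earlier has a scatter of 0.5 percentage points, one standard deviation
- steps that have been proposed: coupling partner + single product -> double product + by-product; substrate + coupling partner -> other mono adduct + by-product; substrate + coupling partner -> single product + by-product; crystals <-> by-product; coupling partner + other mono adduct -> double product + by-product; substrate <-> dormant form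
- percentages count the whole charge, also what has not yet gone in

At early times the single product climbs in every run, and by 5.00 h it has fallen. I take its making and its loss as both pseudo-first-order in coupling partner. Dividing one rate by the other removes the partner. Integrating then leaves one curve in a single variable, the exposure: partner charged times the time past mid-feed.

From above, Thursday's run has dropped to 6.7% at exposure 0.276 M·h, and this flask reaches that exposure at 2.58 h. I tighten this with Wednesday's run, whose 11.1% is the highest reading. Its counted exposure is 0.0950 M·h, and that run charges 0.114 M of partner against 0.11 M of substrate, so I expect the count to run high. This flask reaches that exposure at 1.00 h, which I take as my upper edge; it is an estimate, not a proven bound.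

From below, Thursday's 9.6% stands at 0.0475 M·h, which this flask passes at 0.583 h.

I commit to Friday's middle point, 0.0717 M·h, as the peak exposure, the partner charged times the time past mid-feed at which the single product tops. For this flask that means 0.795 h, with a height between 10.3% and 11.1%.

The forecast says 1 h and 11.5%: "The peak height barely changes, because both steps scale with partner". Its time sits at my upper edge, and its height is above my range.

The flask tops at 0.814 h with 10.9%.

    coupling partner + single product → double product + by-product (k = 0.570 M⁻¹ min⁻¹)
    substrate + coupling partner → other mono adduct + by-product (k = 0.0420 M⁻¹ min⁻¹)
    substrate + coupling partner → single product + by-product (k = 0.120 M⁻¹ min⁻¹)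
    crystals ⇌ by-product, rate k4*(cs4 - [by-product]) while solid is left; crystals form when [by-product] > cs4 (solubility = 33.0 mM, k = 0.420 min⁻¹)
    coupling partner + other mono adduct → double product + by-product (k = 0.0290 M⁻¹ min⁻¹)
    substrate ⇌ dormant form (K = 1.00, k = 0.00690 min⁻¹)

That time is earlier than the forecast's and lies inside my bracket. The top is broad: the flask already holds 10.6% at 0.652 h. The exposure at its best time is 0.0738 M·h, against my 0.0717 M·h. For a neighbour flask with 0.097 M of substrate and the same partner charge, my peak exposure gives the same 0.795 h and I keep the same range of height; the best amount of single product in that neighbour flask is 10.8%.

The data were generated by integration with made-up constants, and the scatter is random.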